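**Retrosynthetic overview**

1. The target is an arene (ring A) joined by a CH2 bridge to a chiral cyclohexadienone (ring B: C1 C=O, C2 butanoyl, C3 C–OH, C4 quaternary, C5 C–OH, C6 bridge carbon). The bridge is cut last: C6–H of the free ring B triketone adds to an ortho-quinone methide of ring A.
2. Ring B is cut at C3–C4 and C5–C6 into a two-carbon piece (C4, C5) and a four-carbon piece (C3, C2, C1, C6). Both bonds are made in one flask: acylation at C4, then aldol addition at C5.
3. Enabling feature: the C5 carbonyl and the prenyl double bond on C4 form a gamma,delta-unsaturated ketone (C5, C4, CH2, CH=, CMe2), the retron of a Grob fragmentation. A temporary bond from C5 to the CMe2 carbon gives a cyclopentanone whose sulfonate-bearing carbinol carbon (the later CH=) fixes enolate geometry and face for building C4; that bond is cut again as ring B closes.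
4. The 2-butanoyl-1,3-dione of ring B (butanoyl C=O, C2, C1, with C6 as CH3) is carried as a 3-propyl-5-methylisoxazole. This keeps C2 non-acidic and makes C6 the only carbon that can be deprotonated.
5. Ring order: isoxazole (step 5); ring B in step 8, with loss of the temporary cyclopentane in the same operation; isoxazole opened in step 9; ring A attached in step 12.

Key step: step 8

Assumption: the keto/enol tautomers of the triketone ring are treated as one compound, and the (R) descriptor refers to the tautomer drawn for the target.

**Route**

Step 1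
Reactants: 1 2,2-dimethylcyclopentane-1,3-dione
Product: 2 (3R)-3-hydroxy-2,2-dimethylcyclopentan-1-one
Conditions: (S)-2-methyl-CBS-oxazaborolidine (10 mol %), BH3·SMe2 (0.6 equiv), THF, -30 °C; MeOH quench
Reagents that add atoms: none
Why: Oxazaborolidine-catalysed (Corey–Bakshi–Shibata) reduction of one of two homotopic carbonyl groups, where the quaternary carbon is the large substituent, so the usual model predicts the (R)-carbinol from the (S)-catalyst (the antipodal catalyst would be used if the sense proved opposite), and substoichiometric borane limits diol formation.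

Step 2
Reactants: 2 (3R)-3-hydroxy-2,2-dimethylcyclopentan-1-one
Product: 3 (1R)-2,2-dimethyl-3-oxocyclopentyl 4-methylbenzenesulfonate
Conditions: TsCl, pyridine, DMAP (cat.), CH2Cl2, 0 to 23 °C
Reagents that add atoms: 4-methylbenzenesulfonyl chloride (TsCl), Cc1ccc(cc1)S(=O)(=O)Cl
Why: Sulfonylation of a secondary alcohol under nucleophilic catalysis, which leaves the carbinol configuration untouched; the neopentyl ester has no beta hydrogen on the quaternary side and should resist substitution and elimination.

Step 3
Reactants: 3 (1R)-2,2-dimethyl-3-oxocyclopentyl 4-methylbenzenesulfonate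
Product: 4 (1R)-2,2,4-trimethyl-3-oxocyclopentyl 4-methylbenzenesulfonate (both C4 epimers)
Conditions: LiN(i-Pr)2 (1.05 equiv), THF, -78 °C; MeI, -78 to -30 °C; aq NH4Cl
Reagents that add atoms: iodomethane (MeI), CI
Why: Kinetic enolate alkylation that is regiospecific because only one alpha carbon carries hydrogen (the other is quaternary); the new methyl-bearing centre may form as a mixture since it is planarised again in step 8.

Step 4
Reactants: 5 ethyl acetoacetate
Product: 6 ethyl (2E)-3-(pyrrolidin-1-yl)but-2-enoate
Conditions: pyrrolidine, toluene, reflux, water separator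
Reagents that add atoms: pyrrolidine, C1CCNC1
Why: Enamine condensation of a beta-keto ester with a secondary amine, driven by azeotropic removal of water.

Step 5
Reactants: 6 ethyl (2E)-3-(pyrrolidin-1-yl)but-2-enoate; 7 1-nitrobutane
Product: 9 ethyl 5-methyl-3-propyl-1,2-oxazole-4-carboxylate, via pyrrolidinyl isoxazoline 8 (not isolated)
Conditions: POCl3, Et3N, CHCl3, 0 to 23 °C
Reagents that add atoms: none
Why: Dehydration of the primary nitroalkane gives the nitrile oxide, whose 1,3-dipolar cycloaddition to the enamine places oxygen on the amine-bearing carbon, and loss of pyrrolidine from isoxazoline 8 aromatises to the 3-propyl-5-methyl isoxazole.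

Step 6
Reactants: 9 ethyl 5-methyl-3-propyl-1,2-oxazole-4-carboxylate
Product: 10 5-methyl-3-propyl-1,2-oxazole-4-carboxylic acid
Conditions: NaOH, EtOH/H2O, 70 °C; then aq HCl
Reagents that add atoms: sodium hydroxide, [Na+].[OH-]
Why: Ester saponification, which a 3-substituted isoxazole should survive because it has no ring hydrogen at C3 for base-induced ring opening.

Step 7
Reactants: 10 5-methyl-3-propyl-1,2-oxazole-4-carboxylic acid
Product: 11 (1H-benzotriazol-1-yl)(5-methyl-3-propyl-1,2-oxazol-4-yl)methanone
Conditions: SOCl2 (1 equiv), 1H-benzotriazole (4 equiv), CH2Cl2, 23 °C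
Reagents that add atoms: 1H-benzotriazole, c1ccc2[nH]nnc2c1
Why: Activation of the acid as its N-acylbenzotriazole through the acid chloride formed in situ, chosen because this acyl donor C-acylates ketone lithium enolates.

Step 8
Reactants: 4 (1R)-2,2,4-trimethyl-3-oxocyclopentyl 4-methylbenzenesulfonate; 11 (1H-benzotriazol-1-yl)(5-methyl-3-propyl-1,2-oxazol-4-yl)methanone
Product: 14 (5R)-6-hydroxy-5-methyl-5-(3-methylbut-2-en-1-yl)-3-propyl-1,2-benzoxazol-4(5H)-one, via C-acylated diketone 12 (not isolated), via fused lithium aldolate 13 (not isolated)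
Conditions: LiN(i-Pr)2 (1.05 equiv), THF, -78 °C; 11, -78 to -30 °C; then LiN(SiMe3)2 (2.5 equiv), -78 to 23 °C; aq NH4Cl
Reagents that add atoms: none
Why: Proposed new method: the lithium enolate of 4 (only one carbon can enolise) should be C-acylated by 11 to give the non-enolisable diketone 12, after which LiN(SiMe3)2 removes a proton from the isoxazole 5-methyl group and the lateral carbanion adds to the cyclopentanone carbonyl to give the cis-fused alkoxide 13. In 13 the bond from the alkoxide carbon to the CMe2 carbon can lie antiperiplanar to the C–OTs bond, so a Grob fragmentation expels tosylate, returns the ring carbonyl and releases the prenyl double bond, and deprotonation of the product at C7 makes the sequence irreversible. The closest known reaction types are C-acylation of ketone lithium enolates by N-acylbenzotriazoles, lateral metalation of 5-methylisoxazole-4-carbonyl compounds with addition to a carbonyl group, and alkoxide-triggered Grob fragmentation of 3-sulfonyloxy ketones; new is their union into one annulation in which the attacking carbanion stays in the new ring. The six-membered ring closes by a 6-(enolexo)-exo-trig aldol addition, and no other ring size is within reach of the carbanion. The quaternary stereocentre is set in the acylation by the (R)-carbinol sulfonate across the ring (attack on the enolate face anti to the OTs group on the envelope flap), and because that controlling centre is destroyed in the fragmentation, the diastereomer ratio of 12 becomes the enantiomer ratio of 14. The step needs C- over O-acylation (lithium counter-ion and the acylbenzotriazole), deprotonation at the 5-methyl and not the 3-propyl group (the 5-alkyl group is conjugated to the 4-acyl group through the ring C=C), and fragmentation over retro-Claisen cleavage or elimination (hindered amide base, quaternary carbon next to the sulfonate carbon).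

Step 9
Reactants: 14 (5R)-6-hydroxy-5-methyl-5-(3-methylbut-2-en-1-yl)-3-propyl-1,2-benzoxazol-4(5H)-one
Product: 16 (4R)-2-butanoyl-3,5-dihydroxy-4-methyl-4-(3-methylbut-2-en-1-yl)cyclohexa-2,5-dien-1-one, via enaminone 15 (not isolated)
Conditions: Mo(CO)6, MeCN/H2O, 80 °C; then 2 M NaOH, EtOH, 70 °C; then 1 M HCl, 0 °C
Reagents that add atoms: water, O
Why: Reductive N–O cleavage of the isoxazole by Mo(CO)6 and water should spare the trisubstituted olefin and give vinylogous amide 15, whose hydrolysis by hydroxide (addition–elimination at the amino-bearing carbon with loss of ammonia) releases the 2-butanoyl-1,3-dione, while the quaternary centre has no acidic hydrogen and cannot epimerise.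

Step 10
Reactants: 17 5-methoxybenzene-1,3-diol; 18 hexanoic acid
Product: 19 1-(2,4-dihydroxy-6-methoxyphenyl)hexan-1-one
Conditions: BF3·OEt2, 85 °C; then aq NaOAc
Reagents that add atoms: none
Why: Friedel–Crafts acylation of a resorcinol-type ring, expected para to one hydroxyl and ortho to the methoxy group as in resorcinol itself, under a Lewis acid that should not cleave the aryl methyl ether.

Step 11
Reactants: 19 1-(2,4-dihydroxy-6-methoxyphenyl)hexan-1-one
Product: 20 1-{3-[(dimethylamino)methyl]-2,4-dihydroxy-6-methoxyphenyl}hexan-1-one
Conditions: N,N-dimethylmethyleneiminium iodide, MeCN, 23 °C; aq NaHCO3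
Reagents that add atoms: N,N-dimethylmethyleneiminium iodide, C=[N+](C)C.[I-]
Why: Mannich reaction of a phenol with a preformed iminium salt, expected at the ring carbon flanked by the two hydroxyl groups, and the basic product can be separated from any isomer by acid–base extraction and crystallisation before the coupling.

Step 12
Reactants: 16 (4R)-2-butanoyl-3,5-dihydroxy-4-methyl-4-(3-methylbut-2-en-1-yl)cyclohexa-2,5-dien-1-one; 20 1-{3-[(dimethylamino)methyl]-2,4-dihydroxy-6-methoxyphenyl}hexan-1-one
Product: 22 (4R)-2-butanoyl-6-[(3-hexanoyl-2,6-dihydroxy-4-methoxyphenyl)methyl]-3,5-dihydroxy-4-methyl-4-(3-methylbut-2-en-1-yl)cyclohexa-2,5-dien-1-one, via ortho-quinone methide 21 (not isolated)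
Conditions: 1,4-dioxane, 90 °C, argon
Reagents that add atoms: none
Why: Thermal loss of dimethylamine from the ortho-hydroxybenzylamine gives ortho-quinone methide 21, which is trapped by Michael addition of the enolic C6–H carbon of 16 (the only free nucleophilic carbon of ring B), and no stereocentre is formed or touched.

**Compound list**

1 | 2,2-dimethylcyclopentane-1,3-dione | CC1(C)C(=O)CCC1=O | starting material
2 | (3R)-3-hydroxy-2,2-dimethylcyclopentan-1-one | CC1(C)C(=O)CC[C@H]1O | intermediate
3 | (1R)-2,2-dimethyl-3-oxocyclopentyl 4-methylbenzenesulfonate | CC1(C)C(=O)CC[C@H]1OS(=O)(=O)c1ccc(C)cc1 | intermediate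
4 | (1R)-2,2,4-trimethyl-3-oxocyclopentyl 4-methylbenzenesulfonate (both C4 epimers) | CC1(C)C(=O)C(C)C[C@H]1OS(=O)(=O)c1ccc(C)cc1 | intermediate
5 | ethyl acetoacetate | CCOC(=O)CC(C)=O | starting material
6 | ethyl (2E)-3-(pyrrolidin-1-yl)but-2-enoate | CCOC(=O)/C=C(\C)N1CCCC1 | intermediate
7 | 1-nitrobutane | CCCC[N+](=O)[O-] | starting material
8 | ethyl 5-methyl-3-propyl-5-(pyrrolidin-1-yl)-4,5-dihydro-1,2-oxazole-4-carboxylate | CCCC1=NOC(C)(N2CCCC2)C1C(=O)OCC | intermediate (not isolated)
9 | ethyl 5-methyl-3-propyl-1,2-oxazole-4-carboxylate | CCCc1noc(C)c1C(=O)OCC | intermediate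
10 | 5-methyl-3-propyl-1,2-oxazole-4-carboxylic acid | CCCc1noc(C)c1C(=O)O | intermediate
11 | (1H-benzotriazol-1-yl)(5-methyl-3-propyl-1,2-oxazol-4-yl)methanone | CCCc1noc(C)c1C(=O)n1nnc2ccccc12 | intermediate
12 | (1R,4R)-2,2,4-trimethyl-4-[(5-methyl-3-propyl-1,2-oxazol-4-yl)carbonyl]-3-oxocyclopentyl 4-methylbenzenesulfonate (acyl group trans to the sulfonate) | CC1(C)C(=O)[C@](C)(C(=O)c2c(C)onc2CCC)C[C@H]1OS(=O)(=O)c1ccc(C)cc1 | intermediate (not isolated)
13 | lithium alkoxide of the cis-fused aldol adduct (isoxazole-fused cyclohexanone fused to the cyclopentane; alkoxide oxygen, angular methyl and sulfonate on the same face) | CCCc1noc2C[C@@]3([O-])C(C)(C)[C@H](OS(=O)(=O)c4ccc(C)cc4)C[C@@]3(C)C(=O)c12.[Li+] | intermediate (not isolated)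
14 | (5R)-6-hydroxy-5-methyl-5-(3-methylbut-2-en-1-yl)-3-propyl-1,2-benzoxazol-4(5H)-one | CCCc1noc2C=C(O)[C@@](C)(CC=C(C)C)C(=O)c12 | intermediate
15 | (6R)-2-(1-aminobutylidene)-5-hydroxy-6-methyl-6-(3-methylbut-2-en-1-yl)cyclohex-4-ene-1,3-dione | CCCC(N)=C1C(=O)C=C(O)[C@@](C)(CC=C(C)C)C1=O | intermediate (not isolated)
16 | (4R)-2-butanoyl-3,5-dihydroxy-4-methyl-4-(3-methylbut-2-en-1-yl)cyclohexa-2,5-dien-1-one | O=C1C=C(O)[C@@](C)(CC=C(C)C)C(O)=C1C(=O)CCC | intermediate
17 | 5-methoxybenzene-1,3-diol | COc1cc(O)cc(O)c1 | starting material
18 | hexanoic acid | CCCCCC(=O)O | starting material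
19 | 1-(2,4-dihydroxy-6-methoxyphenyl)hexan-1-one | CCCCCC(=O)c1c(OC)cc(O)cc1O | intermediate
20 | 1-{3-[(dimethylamino)methyl]-2,4-dihydroxy-6-methoxyphenyl}hexan-1-one | CCCCCC(=O)c1c(OC)cc(O)c(CN(C)C)c1O | intermediate
21 | 4-hexanoyl-3-hydroxy-5-methoxy-2-methylidenecyclohexa-3,5-dien-1-one | CCCCCC(=O)C1=C(O)C(=C)C(=O)C=C1OC | intermediate (not isolated)
22 | (4R)-2-butanoyl-6-[(3-hexanoyl-2,6-dihydroxy-4-methoxyphenyl)methyl]-3,5-dihydroxy-4-methyl-4-(3-methylbut-2-en-1-yl)cyclohexa-2,5-dien-1-one | CCCCCC(=O)c1c(OC)cc(O)c(CC2=C(O)[C@@](C)(CC=C(C)C)C(O)=C(C(=O)CCC)C2=O)c1O | target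

**Count and risks**

Total step count: 12. Longest linear sequence: 7 steps (steps 4, 5, 6, 7, 8, 9, 12).

Steps most likely to fail:

1. Step 8 (proposed new method). What may go wrong: O-acylation of the hindered tetrasubstituted enolate; insufficient face discrimination in the acylation, which would lower the enantiomeric purity of everything downstream; or reversal of the aldol addition before the fragmentation. The fallback uses known reaction types only, sets out from 4 and 11 and comes back at 14. Only the first stage is run (LiN(i-Pr)2, THF, -78 °C, then 11), and diketone 12 is isolated and freed from its diastereomer by chromatography. NaOMe in MeOH at 0 °C should add to the cyclopentanone carbonyl and trigger the Grob fragmentation with an external alkoxide, giving methyl (2S)-2,5-dimethyl-2-[(5-methyl-3-propyl-1,2-oxazol-4-yl)carbonyl]hex-4-enoate F1. LiN(SiMe3)2 (2.2 equiv) in THF at -78 to 0 °C should then close ring B by Claisen condensation of the lateral isoxazolylmethyl carbanion onto the methyl ester, giving 14.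

2. Step 12. What may go wrong: at the temperature needed to unmask the quinone methide, the methylene group may be exchanged between the partners (symmetrical dimers), or the product may cyclodehydrate between a ring A hydroxyl and a ring B carbonyl. The fallback sets out from 19 and comes back at 22. Magnesium-mediated ortho-formylation of 19 (MgCl2, Et3N, paraformaldehyde, MeCN, 80 °C) should give 3-hexanoyl-2,6-dihydroxy-4-methoxybenzaldehyde F2. Reductive alkylation of 16 with F2 at 23 °C (L-proline cat., diethyl 2,6-dimethyl-1,4-dihydropyridine-3,5-dicarboxylate, CH2Cl2) should proceed by Knoevenagel condensation to the alkylidene of 16 and F2 F3, which is not isolated, and conjugate hydride transfer should then give 22 without heating.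

3. Step 3. What may go wrong: proton exchange between the methylated ketone and unreacted enolate (double methylation), or loss of the sulfonate by attack of a nucleophile at the ketone (premature fragmentation) during enolate handling and work-up. The fallback sets out from 2 and comes back at 4. The methyl group is introduced before the leaving group by C-methylation of the alkoxide–enolate dianion of 2 (LiN(i-Pr)2 2.2 equiv, THF, -78 °C; MeI), giving (3R)-3-hydroxy-2,2,5-trimethylcyclopentan-1-one F4, which is then sulfonylated (TsCl, pyridine, DMAP, CH2Cl2) to 4.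

**Further compounds**

F1 | step 8 | methyl (2S)-2,5-dimethyl-2-[(5-methyl-3-propyl-1,2-oxazol-4-yl)carbonyl]hex-4-enoate | COC(=O)[C@@](C)(CC=C(C)C)C(=O)c1c(C)onc1CCC
F2 | step 12 | 3-hexanoyl-2,6-dihydroxy-4-methoxybenzaldehyde | CCCCCC(=O)c1c(OC)cc(O)c(C=O)c1O
F3 | step 12 | Knoevenagel alkylidene of 16 and F2 (arylmethylidene on C6 of ring B, quaternary centre unchanged) | CCCCCC(=O)c1c(OC)cc(O)c(C=C2C(=O)C(C(=O)CCC)=C(O)[C@](C)(CC=C(C)C)C2=O)c1O
F4 | step 3 | (3R)-3-hydroxy-2,2,5-trimethylcyclopentan-1-one (both C5 epimers) | CC1(C)C(=O)C(C)C[C@H]1O
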